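The route rests on disconnecting the dihydrofuran ring of the target at C3–C3a and O1–C2. The 2,3-dihydrobenzofuran has a bare C3 methylene on the arene and a C2 that bears O1 plus a branched three-carbon chain. That is the signature of a 2-iodophenol delivering its C–I carbon and its hydroxyl oxygen to the monosubstituted double bond of a 2-substituted buta-1,3-diene. One ligand-controlled palladium heteroannulation therefore forms both bonds, closes the oxygen ring and sets C2 as S. Its partners are 4-hydroxy-3-iodobenzaldehyde and the silyl ether of 2-methylidenebut-3-en-1-ol. The formyl group later becomes the acrylic acid, and the exocyclic alkene is reduced under catalyst control to fix C2'.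

Key step: step 2

Remark: CIP analysis of the target gives S at ring carbon C2 and S at side-chain carbon C2'; the sense of induction of the chiral ligands in steps 2 and 4 is to be assigned in pilot runs with both antipodes, and the antipode that delivers S is the one meant.

Step 1
Reactants: 1 isoprene monoxide (2-methyl-2-vinyloxirane, racemic)
Product: 3 tert-butyl(dimethyl)[(2-methylidenebut-3-en-1-yl)oxy]silane, via lithium 2-methylidenebut-3-en-1-olate 2 (not isolated)
Conditions: LiN(iPr)2 (1.2 equiv), Et2O/THF, −30 °C → rt; then TBSCl (1.3 equiv), 0 °C → rt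
Reagents that add atoms: tert-butyldimethylsilyl chloride (TBSCl), CC(C)(C)[Si](C)(C)Cl
Why: Base-induced isomerisation of an epoxide to an allylic alcohol (amide-mediated β-elimination of a methyl proton with opening of the C–O bond at the quaternary carbon) should give the dienyl alkoxide, and O-silylation in the same flask avoids isolating the volatile, dimerisation-prone dienol and masks a hydroxyl that could otherwise act as a hydride donor in the next step.

Step 2
Reactants: 3 tert-butyl(dimethyl)[(2-methylidenebut-3-en-1-yl)oxy]silane (2 equiv); 4 4-hydroxy-3-iodobenzaldehyde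
Product: 5 (2S)-2-[3-(tert-butyldimethylsilyloxy)prop-1-en-2-yl]-2,3-dihydro-1-benzofuran-5-carbaldehyde
Conditions: Pd2(dba)3·CHCl3 (5 mol%), chiral sulfinamide monophosphine of the TY-Phos type (20 mol%, antipode giving 2S), PhONa (2 equiv), CH2Cl2, 80 °C, sealed tube
Reagents that add atoms: none
Why: Zerovalent palladium inserts into the C–I bond of 4 (aided by the para formyl group), the arylpalladium iodide adds syn across the monosubstituted alkene of 3 with the aryl group going to the terminal CH2 (new C3–C3a bond), and the resulting π-allylpalladium is captured by the neighbouring phenoxide at the allyl carbon bearing the new benzylic CH2 (new O1–C2 bond), releasing zerovalent palladium. The closest known reaction type is the Larock heteroannulation of ortho-iodophenols with 1,3-dienes (Heck-type insertion followed by Tsuji–Trost etherification), which is established with 2-substituted dienes and in ligand-controlled enantioselective form. The dihydrofuran ring closes by 5-exo attack of the phenoxide oxygen on the π-allyl terminus, anti to palladium. C2 is set by the chiral monophosphine on palladium, which selects between the two diastereomeric allyl complexes (interconverting by π–σ–π isomerisation through the CH2 terminus) in the C–O bond-forming event. The step needs insertion at the vinyl rather than the 1,1-disubstituted alkene, secured by the bulk around the silyloxymethyl-bearing carbon and the preference of aryl for an unsubstituted terminus; attack at the internal rather than the distal allyl carbon, secured by five- over seven-membered ring formation; and cyclisation ahead of β-hydride elimination, secured by the tethered, fully ionised phenoxide. The silyl ether keeps the primary hydroxyl from serving as a hydride source toward arylpalladium.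

Step 3
Reactants: 5 (2S)-2-[3-(tert-butyldimethylsilyloxy)prop-1-en-2-yl]-2,3-dihydro-1-benzofuran-5-carbaldehyde
Product: 6 (2S)-2-(3-hydroxyprop-1-en-2-yl)-2,3-dihydro-1-benzofuran-5-carbaldehyde
Conditions: Bu4NF (1.5 equiv), AcOH (1.5 equiv), THF, 0 °C → rt
Reagents that add atoms: none
Why: Fluoride-mediated desilylation, buffered with acetic acid, should free the primary allylic alcohol without exposing the aldehyde or the allylic aryl ether centre C2 to strong base.

Step 4
Reactants: 6 (2S)-2-(3-hydroxyprop-1-en-2-yl)-2,3-dihydro-1-benzofuran-5-carbaldehyde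
Product: 7 (2S)-2-[(2S)-1-hydroxypropan-2-yl]-2,3-dihydro-1-benzofuran-5-carbaldehyde
Conditions: [Ir(cod)(tBu-PHOX)]BArF4 (2 mol%, ligand antipode matched to 2'S), H2 (1–5 bar), CH2Cl2, rt
Reagents that add atoms: none
Why: Iridium-catalysed asymmetric hydrogenation of a 1,1-disubstituted allylic alcohol with a cationic phosphinooxazoline complex should set C2' as S under catalyst control, because the two alkene substituents (CH2OH versus the branched ring carbon C2) differ clearly in size, while the aryl aldehyde, the aryl ether and C2 are not touched at low hydrogen pressure and room temperature.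

Step 5
Reactants: 7 (2S)-2-[(2S)-1-hydroxypropan-2-yl]-2,3-dihydro-1-benzofuran-5-carbaldehyde; 8 p-coumaric acid ((E)-3-(4-hydroxyphenyl)prop-2-enoic acid, 1.2 equiv)
Product: 9 (2S)-2-[(2S)-5-formyl-2,3-dihydro-1-benzofuran-2-yl]propyl (E)-3-(4-hydroxyphenyl)prop-2-enoate
Conditions: PPh3 (1.3 equiv), DIAD (1.3 equiv, slow addition), THF, 0 °C → rt
Reagents that add atoms: none
Why: Mitsunobu esterification is known to be chemoselective for the carboxyl group of unprotected phenolic acids, since the phosphine–azodicarboxylate betaine is protonated by the more acidic carboxylic acid and the carboxylate displaces the alkoxyphosphonium at the primary carbon, so the phenol, the aldehyde, the E alkene and the adjacent centre C2' remain unchanged.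

Step 6
Reactants: 9 (2S)-2-[(2S)-5-formyl-2,3-dihydro-1-benzofuran-2-yl]propyl (E)-3-(4-hydroxyphenyl)prop-2-enoate; 10 malonic acid (3 equiv)
Product: 12 (2E)-3-{(2S)-2-[(2S)-1-{[(2E)-3-(4-hydroxyphenyl)prop-2-enoyl]oxy}propan-2-yl]-2,3-dihydro-1-benzofuran-5-yl}prop-2-enoic acid (target CNP0224846.1), via arylidenemalonic acid 11 (not isolated)
Conditions: piperidine (0.2 equiv), pyridine, 85 °C; cold 1 M HCl work-up
Reagents that add atoms: none
Why: Knoevenagel–Doebner condensation of the aryl aldehyde with malonic acid should give the arylidenemalonic acid, which decarboxylates in hot pyridine to the thermodynamically favoured E acrylic acid, while the alkyl coumarate ester, the free phenol and both stereocentres are inert to this weakly basic medium.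

Compound list
1 | isoprene monoxide (2-methyl-2-vinyloxirane, racemic) | CC1(C=C)CO1 | starting material
2 | lithium 2-methylidenebut-3-en-1-olate | [Li+].[O-]CC(=C)C=C | intermediate
3 | tert-butyl(dimethyl)[(2-methylidenebut-3-en-1-yl)oxy]silane | C=CC(=C)CO[Si](C)(C)C(C)(C)C | intermediate
4 | 4-hydroxy-3-iodobenzaldehyde | O=Cc1ccc(O)c(I)c1 | starting material
5 | (2S)-2-[3-(tert-butyldimethylsilyloxy)prop-1-en-2-yl]-2,3-dihydro-1-benzofuran-5-carbaldehyde | C=C(CO[Si](C)(C)C(C)(C)C)[C@@H]1Cc2cc(C=O)ccc2O1 | intermediate
6 | (2S)-2-(3-hydroxyprop-1-en-2-yl)-2,3-dihydro-1-benzofuran-5-carbaldehyde | C=C(CO)[C@@H]1Cc2cc(C=O)ccc2O1 | intermediate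
7 | (2S)-2-[(2S)-1-hydroxypropan-2-yl]-2,3-dihydro-1-benzofuran-5-carbaldehyde | C[C@@H](CO)[C@@H]1Cc2cc(C=O)ccc2O1 | intermediate
8 | p-coumaric acid | OC(=O)/C=C/c1ccc(O)cc1 | starting material
9 | (2S)-2-[(2S)-5-formyl-2,3-dihydro-1-benzofuran-2-yl]propyl (E)-3-(4-hydroxyphenyl)prop-2-enoate | C[C@@H](COC(=O)/C=C/c1ccc(O)cc1)[C@@H]1Cc2cc(C=O)ccc2O1 | intermediate
10 | malonic acid | OC(=O)CC(=O)O | starting material
11 | 2-{[(2S)-2-[(2S)-1-{[(2E)-3-(4-hydroxyphenyl)prop-2-enoyl]oxy}propan-2-yl]-2,3-dihydro-1-benzofuran-5-yl]methylidene}propanedioic acid | C[C@@H](COC(=O)/C=C/c1ccc(O)cc1)[C@@H]1Cc2cc(C=C(C(=O)O)C(=O)O)ccc2O1 | intermediate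
12 | (2E)-3-{(2S)-2-[(2S)-1-{[(2E)-3-(4-hydroxyphenyl)prop-2-enoyl]oxy}propan-2-yl]-2,3-dihydro-1-benzofuran-5-yl}prop-2-enoic acid | C[C@@H](COC(=O)/C=C/c1ccc(O)cc1)[C@@H]1Cc2cc(/C=C/C(=O)O)ccc2O1 | target

Total step count: 6
Longest linear sequence: 6 steps (1 → 3 → 5 → 6 → 7 → 9 → 12); compounds 4, 8 and 10 enter directly.

Steps most likely to fail

Step 2. The chiral ligand may give insufficient facial control in the C–O bond-forming allylic substitution, or the ee may erode through reversible re-ionisation of the allylic aryl ether. β-Hydride elimination from the allyl intermediate to an open-chain aryl diene may also compete. The fallback sets out from 3 and 4 and replaces asymmetric catalysis by resolution. The ligand-free Larock protocol (Pd(OAc)2 5 mol%, NaHCO3, n-Bu4NCl, DMF, 80 °C), the most thoroughly established form of this annulation, should give racemic 2-[3-(tert-butyldimethylsilyloxy)prop-1-en-2-yl]-2,3-dihydro-1-benzofuran-5-carbaldehyde F1. Preparative supercritical-fluid chromatography on a polysaccharide chiral stationary phase should then separate the (2S)-enantiomer, which is 5, from (2R)-2-[3-(tert-butyldimethylsilyloxy)prop-1-en-2-yl]-2,3-dihydro-1-benzofuran-5-carbaldehyde F2. The route is rejoined at 5.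

Step 4. Facial selectivity at the terminal alkene may be poor if the resident C2 centre and the catalyst are mismatched, or if hydroxyl coordination overrides the ligand. The double bond may migrate toward C2 before hydrogen is delivered, which would erase that centre, and the aldehyde may be partly reduced. The fallback sets out from 6 and gives up catalyst control in favour of substrate-directed reduction and separation. Hydroxyl-directed hydrogenation with the achiral cationic complex [Rh(nbd)(dppb)]BF4 (H2 50 bar, CH2Cl2, rt; the high pressure suppresses allylic alcohol isomerisation) should give 7 together with its C2' epimer, (2S)-2-[(2R)-1-hydroxypropan-2-yl]-2,3-dihydro-1-benzofuran-5-carbaldehyde F3. The two are diastereomers and should be separable by preparative HPLC on silica. The route is rejoined at 7.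

Step 5. Chemoselectivity between carboxylate and phenoxide as the nucleophile may be lost, giving aryl ether or oligomeric ester–ether formation, and the aldehyde may intercept the phosphine–azodicarboxylate betaine. The fallback sets out from 8 and 7 and uses a protected acid with carbodiimide coupling:
- Bis-silylation of 8 (TBSCl 2.2 equiv, imidazole, DMF, rt) should give tert-butyldimethylsilyl (E)-3-[4-(tert-butyldimethylsilyloxy)phenyl]prop-2-enoate F4.
- Brief treatment with AcOH/THF/H2O at rt should hydrolyse only the silyl ester to (E)-3-[4-(tert-butyldimethylsilyloxy)phenyl]prop-2-enoic acid F5.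
- Steglich esterification of 7 with this acid (EDC·HCl, DMAP cat., CH2Cl2, rt) should give (2S)-2-[(2S)-5-formyl-2,3-dihydro-1-benzofuran-2-yl]propyl (E)-3-[4-(tert-butyldimethylsilyloxy)phenyl]prop-2-enoate F6.
- Buffered desilylation (Bu4NF, AcOH, THF, 0 °C) should return the route at 9.

Further compounds
F1 | step 2 | racemic 2-[3-(tert-butyldimethylsilyloxy)prop-1-en-2-yl]-2,3-dihydro-1-benzofuran-5-carbaldehyde | C=C(CO[Si](C)(C)C(C)(C)C)C1Cc2cc(C=O)ccc2O1
F2 | step 2 | (2R)-2-[3-(tert-butyldimethylsilyloxy)prop-1-en-2-yl]-2,3-dihydro-1-benzofuran-5-carbaldehyde | C=C(CO[Si](C)(C)C(C)(C)C)[C@H]1Cc2cc(C=O)ccc2O1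
F3 | step 4 | (2S)-2-[(2R)-1-hydroxypropan-2-yl]-2,3-dihydro-1-benzofuran-5-carbaldehyde | C[C@H](CO)[C@@H]1Cc2cc(C=O)ccc2O1
F4 | step 5 | tert-butyldimethylsilyl (E)-3-[4-(tert-butyldimethylsilyloxy)phenyl]prop-2-enoate | CC(C)(C)[Si](C)(C)OC(=O)/C=C/c1ccc(O[Si](C)(C)C(C)(C)C)cc1
F5 | step 5 | (E)-3-[4-(tert-butyldimethylsilyloxy)phenyl]prop-2-enoic acid | OC(=O)/C=C/c1ccc(O[Si](C)(C)C(C)(C)C)cc1
F6 | step 5 | (2S)-2-[(2S)-5-formyl-2,3-dihydro-1-benzofuran-2-yl]propyl (E)-3-[4-(tert-butyldimethylsilyloxy)phenyl]prop-2-enoate | C[C@@H](COC(=O)/C=C/c1ccc(O[Si](C)(C)C(C)(C)C)cc1)[C@@H]1Cc2cc(C=O)ccc2O1
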